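**Strategy.** The cyclohexane ring is cut into two three-carbon pieces: C1–C6–C5 (from methyl acrylate) and C2–C3–C4 with both methyl groups (from 3-methylbutan-2-one); ring atoms are numbered as in the target (C1 OAc, C2 ethylidene, C3 Cl, C4 CMe2, C5 Br). The feature exploited is the 1,3-relationship of the heteroatom-bearing carbons C1 and C3 across C2, a latent 1,3-dione flanked by the quaternary C4. One Michael–Claisen [3+3] annulation forms C4–C5 and C1–C2 and gives 4,4-dimethylcyclohexane-1,3-dione. Its precursors are acyclic: a C5 ketone and a C3 acrylate. Later steps place bromide at C5 and chloride at C3 by conjugate additions, build the ethylidene at C2 by aldol chemistry, and set C1 by a catalyst-controlled reduction.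

Key step: step 1

Remark on the chemistry: compounds 7–11 and 14–16 are racemic; where a relative configuration is drawn, the SMILES shows the enantiomer that is carried on. Step 8 selects that enantiomer by diastereomer separation, so at most half of 16 can reach the target.

Step 1
Reactants: 1 3-methylbutan-2-one; 2 methyl acrylate
Product: 4 4,4-dimethylcyclohexane-1,3-dione, via Michael adduct 3 (not isolated)
Conditions: NaOMe (1.1 equiv), MeOH–xylene, 0 °C → reflux; then aq. HCl
Reagents that add atoms: none
Why: Methoxide equilibrates the enolates of 1, and the more substituted one adds to 2 (Michael addition), which forms the C4–C5 bond at the future quaternary carbon and gives keto ester 3; under the same conditions the methyl ketone enolate of 3 attacks the ester carbonyl (Claisen/Dieckmann condensation) and closes the C1–C2 bond with loss of methoxide. The closest known reaction type is the Michael–Claisen [3+3] annulation of ketones with acrylates used for dimedone-type cyclohexane-1,3-diones. The six-membered ring closes in a 6-exo-trig (enolexo) mode by attack of the enolate carbon on the ester C=O. No stereocenter is formed. The step needs regioselectivity between the tertiary and the methyl α-carbon of 1 in the Michael step; it should be secured by reversibility, because only the adduct alkylated at the isopropyl carbon can close to a dione that keeps an acidic C2–H and is drained as its stabilised enolate, whereas the other adduct could only give a non-enolisable 2,2-dimethyl dione that reopens by retro-Claisen cleavage.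

Step 2
Reactants: 4 4,4-dimethylcyclohexane-1,3-dione
Product: 6 3-hydroxy-4,4-dimethylcyclohexa-2,5-dien-1-one, via selenide 5 (not isolated)
Conditions: LiN(i-Pr)2 (2.2 equiv), THF–DMPU, −78 → 0 °C; PhSeBr, −78 °C; then 30% H2O2, 0 °C → rt; aq. HCl
Reagents that add atoms: none
Why: α-Selenenylation and selenoxide syn-elimination run through the dianion of the 1,3-dione; the second deprotonation can only occur at C6 because C4 is quaternary, and the selenoxide can only eliminate toward C5–H, so the C5=C6 double bond should form.

Step 3
Reactants: 6 3-hydroxy-4,4-dimethylcyclohexa-2,5-dien-1-one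
Product: 9 rac-5-bromo-3-methoxy-6,6-dimethylcyclohex-2-en-1-one, via bis(silyl enol ether) 7 (not isolated), via bromo dione 8 (not isolated)
Conditions: Me3SiBr (3 equiv), CH2Cl2, 0 °C → rt; then MeOH (excess), rt
Reagents that add atoms: bromotrimethylsilane, C[Si](C)(C)Br; methanol, CO
Why: 1,4-Addition of a halosilane to an enone: after O-silylation of the enol, bromide should add to C5, the only unsubstituted enone β-carbon, to give 7 and create the C5 stereocenter as a racemate; methanol then releases dione 8, and the hydrogen bromide present catalyses vinylogous ester formation at the less hindered C1 oxygen, away from the gem-dimethyl group.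

Step 4
Reactants: 9 rac-5-bromo-3-methoxy-6,6-dimethylcyclohex-2-en-1-one
Product: 11 rac-5-bromo-4,4-dimethylcyclohex-2-en-1-one, via allylic alcohol 10 (not isolated)
Conditions: i-Bu2AlH (1.3 equiv), CH2Cl2, −78 °C; then 1 M HCl, THF, 0 °C → rt
Reagents that add atoms: water, O
Why: Stork–Danheiser carbonyl transposition: 1,2-reduction of the vinylogous ester carbonyl (C3 in target numbering) and acid hydrolysis of the enol ether with loss of water should give the enone with C1=O and C2=C3, under non-basic conditions that leave the β-bromide at C5 in place.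

Step 5
Reactants: 12 2-bromo-1,1-diethoxyethane
Product: 13 2-bromoacetaldehyde
Conditions: CF3CO2H–H2O (1:1), CHCl3, 0 °C → rt; organic phase dried (MgSO4) and used at once
Reagents that add atoms: water, O
Why: Acid-catalysed acetal hydrolysis; the labile aldehyde is used as a fresh solution.

Step 6
Reactants: 11 rac-5-bromo-4,4-dimethylcyclohex-2-en-1-one; 13 2-bromoacetaldehyde
Product: 15 rac-(2S,3R,5R)-5-bromo-2-(2-bromo-1-hydroxyethyl)-3-chloro-4,4-dimethylcyclohexan-1-one, via titanium enolate 14 (not isolated)
Conditions: TiCl4 (1.2 equiv), CH2Cl2, −78 °C; then 13 (1.5 equiv), −78 → −40 °C; aq. NH4Cl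
Reagents that add atoms: titanium tetrachloride, Cl[Ti](Cl)(Cl)Cl
Why: TiCl4-mediated chloro-aldol reaction (halo-aldol variant of the Morita–Baylis–Hillman reaction): chloride is transferred to the enone β-carbon C3 and enolate 14 adds to 13 at C2; chloride should enter axially on the half-chair that keeps the C5 bromine pseudo-equatorial, that is trans to bromine, since the approach syn to an axial bromine is 1,3-diaxial, and the C2 and carbinol centres are removed in step 7.

Step 7
Reactants: 15 rac-(2S,3R,5R)-5-bromo-2-(2-bromo-1-hydroxyethyl)-3-chloro-4,4-dimethylcyclohexan-1-one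
Product: 16 rac-(2Z,3R,5R)-5-bromo-2-(2-bromoethylidene)-3-chloro-4,4-dimethylcyclohexan-1-one
Conditions: Martin sulfurane Ph2S[OC(CF3)2Ph]2 (1.5 equiv), CH2Cl2, 0 °C → rt
Reagents that add atoms: none
Why: Dehydration of a β-hydroxy ketone toward the acidic C2–H under neutral conditions; the exocyclic enone should form with the bromomethyl group anti to the carbonyl (Z by CIP), the preferred geometry in which the C3 chlorine turns axial to avoid allylic 1,3-strain, and without a C2–H the β-chloride can no longer be eliminated.

Step 8
Reactants: 16 rac-(2Z,3R,5R)-5-bromo-2-(2-bromoethylidene)-3-chloro-4,4-dimethylcyclohexan-1-one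
Product: 17 (1S,2Z,3R,5R)-5-bromo-2-(2-bromoethylidene)-3-chloro-4,4-dimethylcyclohexan-1-ol
Conditions: (R)-Me-CBS oxazaborolidine [(R)-1-methyl-3,3-diphenyltetrahydro-1H,3H-pyrrolo[1,2-c][1,3,2]oxazaborole] (0.5 equiv), catecholborane (1.5 equiv), toluene–CH2Cl2, −78 °C, full conversion; MeOH; chromatography
Reagents that add atoms: none
Why: Corey–Bakshi–Shibata reduction under catalyst control, with the alkylidene side as the large group, should give the (1S)-carbinol from both enantiomers of 16; the (3R,5R) enantiomer then gives 17 and the (3S,5S) enantiomer gives a separable diastereomer, so C1 is set by the catalyst and the absolute configuration at C3 and C5 is selected by this separation.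

Step 9
Reactants: 17 (1S,2Z,3R,5R)-5-bromo-2-(2-bromoethylidene)-3-chloro-4,4-dimethylcyclohexan-1-ol
Product: 18 (1S,2Z,3R,5R)-5-bromo-2-(2-bromoethylidene)-3-chloro-4,4-dimethylcyclohexyl acetate
Conditions: Ac2O (1.5 equiv), i-Pr2NEt (2 equiv), DMAP (5 mol%), CH2Cl2, −20 → 0 °C
Reagents that add atoms: acetic anhydride, CC(=O)OC(C)=O
Why: Acylation of an equatorial secondary allylic alcohol with retention at C1; the hindered amine base and low temperature should avoid quaternisation by the allylic bromide.

**Compound list**

1 | 3-methylbutan-2-one | CC(=O)C(C)C | starting material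
2 | methyl acrylate | C=CC(=O)OC | starting material
3 | methyl 4,4-dimethyl-5-oxohexanoate (Michael adduct, not isolated) | CC(=O)C(C)(C)CCC(=O)OC | intermediate
4 | 4,4-dimethylcyclohexane-1,3-dione | O=C1CC(=O)C(C)(C)CC1 | intermediate
5 | 4,4-dimethyl-6-(phenylselanyl)cyclohexane-1,3-dione (not isolated) | O=C1CC(=O)C(C)(C)CC1[Se]c1ccccc1 | intermediate
6 | 3-hydroxy-4,4-dimethylcyclohexa-2,5-dien-1-one (enol form of 6,6-dimethylcyclohex-4-ene-1,3-dione) | CC1(C)C=CC(=O)C=C1O | intermediate
7 | rac-5-bromo-6,6-dimethyl-1,3-bis(trimethylsilyloxy)cyclohexa-1,3-diene (not isolated) | C[Si](C)(C)OC1=CC(O[Si](C)(C)C)=CC(Br)C1(C)C | intermediate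
8 | rac-5-bromo-4,4-dimethylcyclohexane-1,3-dione (not isolated) | O=C1CC(=O)C(C)(C)C(Br)C1 | intermediate
9 | rac-5-bromo-3-methoxy-6,6-dimethylcyclohex-2-en-1-one | COC1=CC(=O)C(C)(C)C(Br)C1 | intermediate
10 | 5-bromo-3-methoxy-6,6-dimethylcyclohex-2-en-1-ol (racemic diastereomers, not isolated) | COC1=CC(O)C(C)(C)C(Br)C1 | intermediate
11 | rac-5-bromo-4,4-dimethylcyclohex-2-en-1-one | O=C1C=CC(C)(C)C(Br)C1 | intermediate
12 | 2-bromo-1,1-diethoxyethane | CCOC(CBr)OCC | starting material
13 | 2-bromoacetaldehyde | O=CCBr | intermediate
14 | trichloro{[5-bromo-3-chloro-4,4-dimethylcyclohex-1-en-1-yl]oxy}titanium, 3,5-trans (racemic, not isolated) | Cl[Ti](Cl)(Cl)OC1=C[C@@H](Cl)C(C)(C)[C@H](Br)C1 | intermediate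
15 | rac-(2S,3R,5R)-5-bromo-2-(2-bromo-1-hydroxyethyl)-3-chloro-4,4-dimethylcyclohexan-1-one (carbinol epimers) | O=C1C[C@@H](Br)C(C)(C)[C@H](Cl)[C@H]1C(O)CBr | intermediate
16 | rac-(2Z,3R,5R)-5-bromo-2-(2-bromoethylidene)-3-chloro-4,4-dimethylcyclohexan-1-one | O=C1C[C@@H](Br)C(C)(C)[C@H](Cl)/C1=C\CBr | intermediate
17 | (1S,2Z,3R,5R)-5-bromo-2-(2-bromoethylidene)-3-chloro-4,4-dimethylcyclohexan-1-ol | O[C@H]1C[C@@H](Br)C(C)(C)[C@H](Cl)/C1=C\CBr | intermediate
18 | (1S,2Z,3R,5R)-5-bromo-2-(2-bromoethylidene)-3-chloro-4,4-dimethylcyclohexyl acetate | CC(=O)O[C@H]1C[C@@H](Br)C(C)(C)[C@H](Cl)/C1=C\CBr | target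

**Step count.** Total steps: 9. Longest linear sequence: 8 (steps 1–4 and 6–9).

**Steps most likely to fail**

Step 8. The risk is poor diastereofacial control: for the (3R,5R) enantiomer the catalyst may have to override an intrinsic preference of hydride to approach anti to the axial C3 chlorine. This would lower the yield of 17, not its enantiomeric purity. The fallback uses inversion instead of direct delivery. From 16, reduction with the (S)-configured oxazaborolidine and catecholborane, where catalyst and substrate bias should cooperate for the (3R,5R) enantiomer, should give (1R,2Z,3R,5R)-5-bromo-2-(2-bromoethylidene)-3-chloro-4,4-dimethylcyclohexan-1-ol F6 after separation from the diastereomer formed from the other enantiomer. Mitsunobu inversion with acetic acid (PPh3 and diisopropyl azodicarboxylate premixed, so that no free phosphine meets the allylic bromide) then returns to the route at 18.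

Step 6. The risks are slow or reversible chloride transfer to the neopentyl β-carbon C3, retro-aldol cleavage, and loss of HCl from the adduct. The fallback makes a Morita–Baylis–Hillman-type alcohol first and chlorinates afterwards. From 11, ZnI2-catalysed 1,4-addition of PhSSiMe3 gives [5-bromo-4,4-dimethyl-3-(phenylsulfanyl)cyclohex-1-en-1-yl]oxy(trimethyl)silane F2. Mukaiyama aldol addition to 13 (BF3·OEt2, −78 °C) gives 5-bromo-2-(2-bromo-1-hydroxyethyl)-4,4-dimethyl-3-(phenylsulfanyl)cyclohexan-1-one F3. Oxidation with mCPBA gives the sulfoxide 5-bromo-2-(2-bromo-1-hydroxyethyl)-4,4-dimethyl-3-(phenylsulfinyl)cyclohexan-1-one F4, whose syn-elimination on warming gives 5-bromo-2-(2-bromo-1-hydroxyethyl)-4,4-dimethylcyclohex-2-en-1-one F5. SOCl2 in Et2O then converts the allylic alcohol into the transposed chloride (SNi′, chloride to C3, double bond to the exocyclic position) and returns to the route at 16.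

Step 3. The risks are loss of HBr from bromo dione 8 in acidic methanol (return to the conjugated dienone) and incomplete regiocontrol of the etherification in the telescoped procedure. The fallback reverses the order and adds bromide to the preformed vinylogous ester. From 6, etherification with MeOH and catalytic TsOH gives 3-methoxy-6,6-dimethylcyclohexa-2,4-dien-1-one F1. 1,6-Addition of dry HBr in CH2Cl2 at −78 °C (protonation at the carbonyl oxygen, bromide to C5) then returns to the route at 9.

Further compounds
F1 | step 3 | 3-methoxy-6,6-dimethylcyclohexa-2,4-dien-1-one | COC1=CC(=O)C(C)(C)C=C1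
F2 | step 6 | [5-bromo-4,4-dimethyl-3-(phenylsulfanyl)cyclohex-1-en-1-yl]oxy(trimethyl)silane (racemic diastereomers) | C[Si](C)(C)OC1=CC(Sc2ccccc2)C(C)(C)C(Br)C1
F3 | step 6 | 5-bromo-2-(2-bromo-1-hydroxyethyl)-4,4-dimethyl-3-(phenylsulfanyl)cyclohexan-1-one (racemic diastereomers) | O=C1CC(Br)C(C)(C)C(Sc2ccccc2)C1C(O)CBr
F4 | step 6 | 5-bromo-2-(2-bromo-1-hydroxyethyl)-4,4-dimethyl-3-(phenylsulfinyl)cyclohexan-1-one (racemic diastereomers, not isolated) | O=C1CC(Br)C(C)(C)C(S(=O)c2ccccc2)C1C(O)CBr
F5 | step 6 | 5-bromo-2-(2-bromo-1-hydroxyethyl)-4,4-dimethylcyclohex-2-en-1-one (racemic diastereomers) | O=C1CC(Br)C(C)(C)C=C1C(O)CBr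
F6 | step 8 | (1R,2Z,3R,5R)-5-bromo-2-(2-bromoethylidene)-3-chloro-4,4-dimethylcyclohexan-1-ol | O[C@@H]1C[C@@H](Br)C(C)(C)[C@H](Cl)/C1=C\CBr
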